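## Analysis of the target

Target 19 is an isoflavanone in which ring A (C4a–C8a) is fused to the dihydropyranone ring C (O1, C2, C3, C4) and carries hydroxyls on C5 and C7 and a prenyl group on C6, while C3 bears ring B, a 4′-hydroxy-3′-prenylphenyl group. C3 is the only stereocentre and is (R), so only the absolute sense has to be controlled. It is tertiary, benzylic and α to the C4 ketone, so it can be lost by enolisation in base or acid, or by reversible opening of ring C through loss of the O1 aryloxide. The two trisubstituted alkenes exclude hydrogenolysis and strong electrophiles, and each prenyl group sits next to a phenol onto which acid would cyclise it to a dimethylchroman. Ring A also poses a regiochemical question, since the prenyl group must lie at C6, between the two hydroxyls, and not at C8. The difficulty is to create the labile C3 centre late, in one absolute sense, and then free the phenols without epimerising it. The strategy rests on two latent polarities: because C3 lies para to the 4′-hydroxyl across ring B, loss of a leaving group from C3 makes it the electrophilic exocyclic carbon of a para-quinone methide. C4, attached to C4a next to the O1-bearing carbon C8a, corresponds to the formyl carbon of an O-alkylated salicylaldehyde, which carbene catalysis can turn into an acyl anion equivalent.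

## Retrosynthetic reasoning

**19 from 18.** Only two O–Si bonds on ring A are cut. Silyl ethers are chosen because buffered fluoride removes them without acid that would cyclise a prenyl group and without base that would enolise C3. The 4′-hydroxyl is already free in 18, because the key step leaves it so.

**18 from 16 through 17.** The C3–C4 bond is cut. It is the one bond whose formation both closes ring C and creates the stereocentre, with both carbons already at their final oxidation level. Normal polarity (C3 enolate, C4 acyl cation) gives no hold on the configuration. Reversed polarity makes C4 a catalyst-bound acyl anion and C3 an acceptor, which is possible only because ring B carries its hydroxyl para to C3. Quinone methide 17 cannot be stored, so it is released in the flask from sulfone 16 by base. C3 is planar in 17, so racemic 16 is sufficient. The forward step has to release 17 slowly, close the six-membered ring at carbon and choose one face.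

**16 from 15.** The 4′-oxygen is masked as an allyl ether. A para-hydroxybenzyl sulfone loses sulfinate in any basic medium, so the phenol must stay capped until the key step. The cap must come off without base, acid or fluoride, which points to allyl transfer to zerovalent palladium.

**15 from 6 and 14.** The O1–C2 ether bond is cut, which divides the molecule into two halves of similar size. The sulfonyl group is already on 14, so no redox step follows the union. A sequence through a ketone at the future C3 was set aside. Its hydride reduction would have to spare the ring A formyl group, and a salicylaldehyde O-alkylated by a ketone-bearing chain tends to close to a benzofuran by aldol condensation. The forward reaction is a dehydrative etherification of a primary alcohol with an acidic phenol.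

**14 back to 7, 2 and 11.** The C2–C3 bond comes from hydroxymethylation of carbanion 13 of benzyl sulfone 12. The C–S bond comes from benzylic substitution of alcohol 10 by sulfinate 11. Alcohol 10 comes from aldehyde 9 and thus from phenol 8, made by ortho C-prenylation of 7 with 2.

**6 back to 1 and 2.** The C4–C4a bond is made by ortho-formylation of phenol 5. Phenol 5 is symmetric: its two ortho positions are equivalent and its para position carries the prenyl group. The formyl group can therefore enter only where it places the prenyl group at C6, and the C6/C8 question does not arise. Phenol 5 comes from tris-silyl ether 4 by loss of the one unhindered silyl group, 4 from triol 3, and 3 from 1 and 2.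

## Alternatives that were turned down

Alternative 1: Ring A is made last. The C4a–C5 bond is cut, which leads back to pyranone keto ester A2, a 4-pyranone that already carries ring B and a four-carbon keto ester arm. Mg(OMe)2 in hot methanol would enolise the arm of A2, the pyranone carbon that becomes C4a would attack the ester carbonyl (C5), and loss of methanol and tautomerisation would give isoflavone A1.
- For: the prenyl group sits between the two carbonyls of the arm and can only end at C6, and ring A needs no protecting groups. On both points it is stronger than the chosen route, which must desymmetrise a phloroglucinol and carry two silyl ethers.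
- Against: A1 has a C2=C3 double bond and no stereocentre. The target would need an enantioselective conjugate reduction that spares two prenyl alkenes and stops at the ketone, so further redox steps are likely. Hot alkoxide can also open the pyranone of A2 at its unsubstituted enol ether carbon.
- In its place the chosen route sets C3 in the ring-forming step, at the final oxidation level.

Alternative 2: Three bonds of ring C are cut at once (C8a–O1, C4a–C4, O1–C2), leading to silyl triflate A4 and acrylic acid A5. CsF would generate the aryne from A4. The carboxylate of A5 would add at the future C8a, the aryl anion at C4a would attack the acyl carbon, and the freed phenoxide would close ring C by oxa-Michael addition to give A3.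
- For: three bonds and the whole of ring C form in one flask, by a sequence of known type. In bond economy and precedent it is stronger than the chosen key step.
- Against: C3 arises by uncontrolled protonation of an enolate, so A3 is racemic. A4 is a pentasubstituted benzene that needs several steps. The three methoxymethyl ethers of A3 need protic acid at the end, which is the condition under which prenyl groups cyclise and C3 enolises.
- In its place the chosen route gives one bond only, but with absolute control at C3 and a fluoride-labile protecting set.

Alternative 3: The C2–C3 bond is cut and C2 is traced to an O-methyl group on ring A, so the precursor is diazoketone A7. The divalent rhodium carboxylate Rh2(S-PTTL)4 (or its mirror image) would expel dinitrogen from A7, and the carbene would insert into a C–H bond of the ortho methoxy group to give A6.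
- For: C3 is also set catalytically in the ring-forming step. The medium is neutral, so the new centre never meets base, and A7 is a storable compound. On both points it is stronger than the chosen route.
- Against: the ether oxygen of A7 stands in a 1,5-relationship to the carbene carbon. Attack on oxygen to a five-membered oxonium ylide, followed by a 1,2-methyl shift to a benzofuranone, is geometrically favoured over insertion into a primary C–H bond through a six-membered transition state. The prenyl alkenes and donor-rich arenes are further carbene traps. Ring A still needs desymmetrising (one methyl ether, two silyl ethers).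
- In its place the chosen route is metal-free, and the only bond its reacting centres can form in a six-membered closure is C3–C4.

Key step: step 12

The enantiomer of the aminoindanol-derived triazolium salt that delivers the acyl carbon to the Re face of C3 is used in step 12.

Abbreviations: prenyl = 3-methylbut-2-enyl; TBS = tert-butyldimethylsilyl; Ts = p-tolylsulfonyl.

## Route

Step 1
Reactants: 1 phloroglucinol; 2 prenyl bromide
Product: 3 2-prenylbenzene-1,3,5-triol
Conditions: KOH (1.0 equiv), H2O, 0 °C to rt; 1 in excess (1.5 equiv)
Reagents that add atoms: none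
Why: C-Alkylation of the ambident phloroglucinolate, favoured in water because the oxygen is solvated; the excess of 1 holds the reaction at the mono-prenyl stage. All three ring positions are equivalent, so only one mono-C-prenyl isomer can form.

Step 2
Reactants: 3 2-prenylbenzene-1,3,5-triol
Product: 4 1,3,5-tris(TBS-oxy)-2-prenylbenzene
Conditions: TBSCl (3.6 equiv), imidazole (7 equiv), DMF, rt to 40 °C
Reagents that add atoms: tert-butyldimethylsilyl chloride, CC(C)(C)[Si](C)(C)Cl
Why: Exhaustive imidazole-promoted silylation of the three phenols; no selectivity is asked of this step.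

Step 3
Reactants: 4 1,3,5-tris(TBS-oxy)-2-prenylbenzene
Product: 5 3,5-bis(TBS-oxy)-4-prenylphenol
Conditions: K2CO3 (1.0 equiv), MeOH–THF (2:1), −10 to 0 °C; aq. NH4Cl
Reagents that add atoms: none
Why: Base-mediated methanolysis of an aryl silyl ether. The silyl group para to the prenyl chain has two free ortho positions, while the other two are shielded by the prenyl CH2. The phenoxide formed after the first cleavage makes the ring too electron-rich to lose a second silyl group readily.

Step 4
Reactants: 5 3,5-bis(TBS-oxy)-4-prenylphenol
Product: 6 2,4-bis(TBS-oxy)-6-hydroxy-3-prenylbenzaldehyde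
Conditions: MgCl2 (2 equiv), Et3N (4 equiv), (CH2O)n (6 equiv), THF, reflux; aq. NH4Cl
Reagents that add atoms: paraformaldehyde (formaldehyde), C=O
Why: Magnesium-mediated ortho-formylation (Casnati–Skattebøl): the magnesium phenoxide delivers formaldehyde to the ortho carbon and a second formaldehyde accepts hydride to leave the aldehyde. The two ortho positions of 5 are equivalent and the para position is blocked, so the formyl group can only enter at the future C4a.

Step 5
Reactants: 7 4-hydroxybenzaldehyde; 2 prenyl bromide
Product: 8 4-hydroxy-3-prenylbenzaldehyde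
Conditions: KOH (1.1 equiv), H2O, rt
Reagents that add atoms: none
Why: ortho-C-Alkylation of the phenoxide in water, as in step 1. The para position is occupied by the formyl group, which also tempers the ring against a second alkylation.

Step 6
Reactants: 8 4-hydroxy-3-prenylbenzaldehyde
Product: 9 4-(allyloxy)-3-prenylbenzaldehyde
Conditions: allyl bromide (1.3 equiv), K2CO3 (2 equiv), acetone, reflux
Reagents that add atoms: allyl bromide, C=CCBr
Why: Williamson ether synthesis. The allyl ether masks the phenol, which would otherwise expel sulfinate in every later basic step.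

Step 7
Reactants: 9 4-(allyloxy)-3-prenylbenzaldehyde
Product: 10 [4-(allyloxy)-3-prenylphenyl]methanol
Conditions: NaBH4 (0.5 equiv), MeOH, 0 °C
Reagents that add atoms: none
Why: Borohydride reduction of an aryl aldehyde; the isolated alkenes and the allyl ether are inert.

Step 8
Reactants: 10 [4-(allyloxy)-3-prenylphenyl]methanol; 11 sodium 4-methylbenzenesulfinate
Product: 12 1-(allyloxy)-2-prenyl-4-[(p-tolylsulfonyl)methyl]benzene
Conditions: 11 (2 equiv), HCO2H–H2O–THF, rt
Reagents that add atoms: none
Why: Acid-promoted SN1 substitution: the 4-alkoxybenzyl cation is captured at sulfur by toluenesulfinic acid, and any sulfinate O-ester reverts under the acidic conditions. With the phenol capped there is no free hydroxyl for the ortho prenyl group to cyclise onto.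

Step 9
Reactants: 12 1-(allyloxy)-2-prenyl-4-[(p-tolylsulfonyl)methyl]benzene
Product: 14 rac-2-[4-(allyloxy)-3-prenylphenyl]-2-(p-tolylsulfonyl)ethanol, via lithiated sulfone 13 (not isolated)
Conditions: n-BuLi (1.05 equiv), THF, −78 °C; then (CH2O)n (5 equiv), −78 °C to rt; aq. NH4Cl
Reagents that add atoms: paraformaldehyde (formaldehyde), C=O
Why: Deprotonation of the benzylic sulfone (pKa about 23) and hydroxymethylation of the sulfonyl carbanion, which forms the C2–C3 bond of the target. The sulfonyl-bearing carbon is a racemic centre of no consequence, since it becomes planar in step 12.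

Step 10
Reactants: 6 2,4-bis(TBS-oxy)-6-hydroxy-3-prenylbenzaldehyde; 14 rac-2-[4-(allyloxy)-3-prenylphenyl]-2-(p-tolylsulfonyl)ethanol
Product: 15 rac-6-{2-[4-(allyloxy)-3-prenylphenyl]-2-(p-tolylsulfonyl)ethoxy}-2,4-bis(TBS-oxy)-3-prenylbenzaldehyde
Conditions: PPh3 (1.5 equiv), DIAD (1.5 equiv), THF, 0 °C to rt
Reagents that add atoms: none
Why: Mitsunobu etherification of the primary alcohol with the acidic salicylaldehyde phenol forms O1–C2. If the activated alcohol first eliminates to the vinyl sulfone, conjugate addition of the same phenoxide leads to the same constitution.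

Step 11
Reactants: 15 rac-6-{2-[4-(allyloxy)-3-prenylphenyl]-2-(p-tolylsulfonyl)ethoxy}-2,4-bis(TBS-oxy)-3-prenylbenzaldehyde
Product: 16 rac-6-[2-(4-hydroxy-3-prenylphenyl)-2-(p-tolylsulfonyl)ethoxy]-2,4-bis(TBS-oxy)-3-prenylbenzaldehyde
Conditions: Pd(PPh3)4 (5 mol %), 11 (1.5 equiv), AcOH (2 equiv), THF, rt
Reagents that add atoms: none
Why: Tsuji–Trost deallylation: the zerovalent palladium complex ionises the aryl allyl ether, sulfinate traps the allyl fragment as a sulfone and acetic acid protonates the phenoxide. Sulfinate is the safe scavenger here, because any quinone methide formed in passing is returned by it to 16.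

Step 12
Reactants: 16 rac-6-[2-(4-hydroxy-3-prenylphenyl)-2-(p-tolylsulfonyl)ethoxy]-2,4-bis(TBS-oxy)-3-prenylbenzaldehyde
Product: 18 (R)-5,7-bis(TBS-oxy)-3-(4-hydroxy-3-prenylphenyl)-6-prenylchroman-4-one, via para-quinone methide 17 (not isolated)
Conditions: cis-2-(pentafluorophenyl)-5a,10b-dihydro-4H,6H-indeno[2,1-b][1,2,4]triazolo[4,3-d][1,4]oxazin-2-ium tetrafluoroborate (20 mol %, enantiomer that gives the required C3 configuration), K2CO3 (1.5 equiv), toluene, 0 °C, 16 added slowly at high dilution; AcOH quench at 0 °C
Reagents that add atoms: none
Why: Proposed new method: K2CO3 deprotonates the 4′-phenol of 16 and the phenoxide expels toluenesulfinate by 1,6-elimination, so both enantiomers of the sulfone give the same planar quinone methide 17; the triazolylidene adds to the ring A formyl group, proton transfer gives the Breslow intermediate, its nucleophilic carbon attacks the exocyclic carbon of 17 (the future C3) with re-aromatisation of ring B, and loss of the carbene leaves the C4 ketone. The closest known reactions are the enantioselective intramolecular Stetter cyclisation of O-tethered salicylaldehyde acceptors to 3-substituted chroman-4-ones and the carbene-catalysed 1,6-addition of aldehydes to para-quinone methides; new here is their combination on an unhindered quinone methide released in the flask. Ring C closes in a 6-exo-trig mode, the acceptor C=C lying outside the new ring. C3 is set by the catalyst alone: the aminoindane wall shields one face of the Breslow intermediate, and delivery to the Re face of the exocyclic carbon (C2, C1′ and H clockwise) gives (R); the E and Z forms of 17 differ only in the remote 3′-prenyl group and present the same local faces. The step needs C-acylation to outrun O-attack of a phenoxide on 17, tautomerisation of 17 to a 4-hydroxystyryl enol ether and capture of free carbene by 17; the six-membered intramolecular delivery, slow addition and a sparingly soluble base that keeps 17 scarce should secure this. The base must also take the phenol proton (pKa about 10) and not the C–H next to sulfur (pKa above 20), whose removal would expel the ring A aryloxide. Epimerisation of the product C3–H is held back by the low temperature, by the donor-rich ring A that lowers the acidity of the aryl ketone, and by the acid quench before warming.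

Step 13
Reactants: 18 (R)-5,7-bis(TBS-oxy)-3-(4-hydroxy-3-prenylphenyl)-6-prenylchroman-4-one
Product: 19 (R)-5,7-dihydroxy-3-(4-hydroxy-3-prenylphenyl)-6-prenylchroman-4-one (target)
Conditions: Bu4NF (3 equiv), AcOH (3 equiv), THF, 0 °C
Reagents that add atoms: none
Why: Fluoride cleavage of the two aryl silyl ethers. Acetic acid keeps the medium near neutral, so the phenoxides can neither enolise C3 nor open ring C by β-elimination, and the prenyl groups are untouched; C3 stays (R).

## Compound list

1 | phloroglucinol | Oc1cc(O)cc(O)c1 | starting material
2 | prenyl bromide | CC(C)=CCBr | starting material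
3 | 2-prenylbenzene-1,3,5-triol | CC(C)=CCc1c(O)cc(O)cc1O | intermediate
4 | 1,3,5-tris(TBS-oxy)-2-prenylbenzene | CC(C)=CCc1c(O[Si](C)(C)C(C)(C)C)cc(O[Si](C)(C)C(C)(C)C)cc1O[Si](C)(C)C(C)(C)C | intermediate
5 | 3,5-bis(TBS-oxy)-4-prenylphenol | CC(C)=CCc1c(O[Si](C)(C)C(C)(C)C)cc(O)cc1O[Si](C)(C)C(C)(C)C | intermediate
6 | 2,4-bis(TBS-oxy)-6-hydroxy-3-prenylbenzaldehyde | O=Cc1c(O)cc(O[Si](C)(C)C(C)(C)C)c(CC=C(C)C)c1O[Si](C)(C)C(C)(C)C | intermediate
7 | 4-hydroxybenzaldehyde | O=Cc1ccc(O)cc1 | starting material
8 | 4-hydroxy-3-prenylbenzaldehyde | CC(C)=CCc1cc(C=O)ccc1O | intermediate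
9 | 4-(allyloxy)-3-prenylbenzaldehyde | CC(C)=CCc1cc(C=O)ccc1OCC=C | intermediate
10 | [4-(allyloxy)-3-prenylphenyl]methanol | CC(C)=CCc1cc(CO)ccc1OCC=C | intermediate
11 | sodium 4-methylbenzenesulfinate | Cc1ccc(cc1)S(=O)[O-].[Na+] | starting material
12 | 1-(allyloxy)-2-prenyl-4-[(p-tolylsulfonyl)methyl]benzene | CC(C)=CCc1cc(CS(=O)(=O)c2ccc(C)cc2)ccc1OCC=C | intermediate
13 | α-lithio derivative of sulfone 12 (not isolated) | CC(C)=CCc1cc([CH-]S(=O)(=O)c2ccc(C)cc2)ccc1OCC=C.[Li+] | intermediate
14 | rac-2-[4-(allyloxy)-3-prenylphenyl]-2-(p-tolylsulfonyl)ethanol | CC(C)=CCc1cc(C(CO)S(=O)(=O)c2ccc(C)cc2)ccc1OCC=C | intermediate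
15 | rac-6-{2-[4-(allyloxy)-3-prenylphenyl]-2-(p-tolylsulfonyl)ethoxy}-2,4-bis(TBS-oxy)-3-prenylbenzaldehyde | O=Cc1c(OCC(c2ccc(OCC=C)c(CC=C(C)C)c2)S(=O)(=O)c2ccc(C)cc2)cc(O[Si](C)(C)C(C)(C)C)c(CC=C(C)C)c1O[Si](C)(C)C(C)(C)C | intermediate
16 | rac-6-[2-(4-hydroxy-3-prenylphenyl)-2-(p-tolylsulfonyl)ethoxy]-2,4-bis(TBS-oxy)-3-prenylbenzaldehyde | O=Cc1c(OCC(c2ccc(O)c(CC=C(C)C)c2)S(=O)(=O)c2ccc(C)cc2)cc(O[Si](C)(C)C(C)(C)C)c(CC=C(C)C)c1O[Si](C)(C)C(C)(C)C | intermediate
17 | para-quinone methide: 2,4-bis(TBS-oxy)-6-[2-(4-oxo-3-prenylcyclohexa-2,5-dien-1-ylidene)ethoxy]-3-prenylbenzaldehyde, E/Z mixture (not isolated) | O=Cc1c(OCC=C2C=CC(=O)C(CC=C(C)C)=C2)cc(O[Si](C)(C)C(C)(C)C)c(CC=C(C)C)c1O[Si](C)(C)C(C)(C)C | intermediate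
18 | (R)-5,7-bis(TBS-oxy)-3-(4-hydroxy-3-prenylphenyl)-6-prenylchroman-4-one | CC(C)=CCc1cc([C@@H]2COc3cc(O[Si](C)(C)C(C)(C)C)c(CC=C(C)C)c(O[Si](C)(C)C(C)(C)C)c3C2=O)ccc1O | intermediate
19 | (R)-5,7-dihydroxy-3-(4-hydroxy-3-prenylphenyl)-6-prenylchroman-4-one | CC(C)=CCc1cc([C@@H]2COc3cc(O)c(CC=C(C)C)c(O)c3C2=O)ccc1O | target

## Step count and least certain steps

Total: 13 steps. Longest linear sequence: 9 steps (steps 5 to 13, from 7). The ring A branch (steps 1 to 4) joins at step 10.

**Step 12 (key step, new method).** Several processes may compete. Carbene addition to the formyl group may be slow, since it is flanked on both sides and donor-rich, so the quinone methide may be consumed by phenoxide O-alkylation or by tautomerisation. The carbene may be captured irreversibly by the quinone methide. The ring A aryloxide may be expelled after deprotonation next to sulfur. A silyl group may transfer from ring A to the ring B phenoxide. Facial selectivity may be poor, or C3 may epimerise after closure.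

The fallback uses known chemistry, sets out from 15 and returns at 18, with C3 as the nucleophile and C4 as the electrophile. LiN(SiMe3)2 in THF at −78 °C deprotonates 15 next to sulfur, and the carbanion adds to the formyl group to give 3-[4-(allyloxy)-3-prenylphenyl]-5,7-bis(TBS-oxy)-6-prenyl-3-(p-tolylsulfonyl)chroman-4-ol F1; if the aryloxide is expelled first, oxa-Michael addition and aldol closure lead to the same ring. Dess–Martin periodinane then oxidises F1 to rac-3-[4-(allyloxy)-3-prenylphenyl]-5,7-bis(TBS-oxy)-6-prenyl-3-(p-tolylsulfonyl)chroman-4-one F2. SmI2 in THF at −78 °C cleaves the C–S bond of F2, and the samarium enolate is protonated by a C2-symmetric chiral diol (enantioselective protonation, known for samarium enolates of 2-aryl cycloalkanones) to give (R)-3-[4-(allyloxy)-3-prenylphenyl]-5,7-bis(TBS-oxy)-6-prenylchroman-4-one F3. Deallylation of F3 under the conditions of step 11 gives 18.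

**Step 10.** The activated alcohol may dehydrate, and substitution at the β-branched carbon may be slow. The fallback sets out from 14 and returns at 15, and makes the elimination deliberate. MsCl and Et3N convert 14 into rac-2-[4-(allyloxy)-3-prenylphenyl]-2-(p-tolylsulfonyl)ethyl methanesulfonate F4, which loses methanesulfonate in the same flask to give 1-(allyloxy)-2-prenyl-4-[1-(p-tolylsulfonyl)ethenyl]benzene F5. Phenol 6 is then added to F5 by oxa-Michael addition under catalytic PBu3 to give 15.

**Step 3.** A second silyl group may be lost, or cleavage may occur at a hindered oxygen. The fallback sets out from 3 and returns at 5, and differentiates the oxygens by acylation instead. Pivaloyl chloride (1 equiv) and pyridine at −40 °C should acylate the least hindered hydroxyl of 3 to give 3,5-dihydroxy-4-prenylphenyl pivalate F6. TBSCl and imidazole then give 3,5-bis(TBS-oxy)-4-prenylphenyl pivalate F7, and i-Bu2AlH at −78 °C removes the ester to give 5.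

**Step 4.** Formylation next to a bulky silyloxy group may be slow, and silyl groups may be lost in the hot amine medium. The fallback sets out from 5 and returns at 15, and reverses the order of events. Mitsunobu coupling of 5 with 14 gives rac-1-(allyloxy)-4-{2-[3,5-bis(TBS-oxy)-4-prenylphenoxy]-1-(p-tolylsulfonyl)ethyl}-2-prenylbenzene F8. Vilsmeier–Haack formylation of F8 (POCl3, DMF, 0 °C; aq. NaOAc) then gives 15; it acts on the trioxygenated ring, whose two open positions are equivalent.

## Further compounds

F1 | step 12 | 3-[4-(allyloxy)-3-prenylphenyl]-5,7-bis(TBS-oxy)-6-prenyl-3-(p-tolylsulfonyl)chroman-4-ol (racemic, diastereomer mixture) | OC1c2c(O[Si](C)(C)C(C)(C)C)c(CC=C(C)C)c(O[Si](C)(C)C(C)(C)C)cc2OCC1(c1ccc(OCC=C)c(CC=C(C)C)c1)S(=O)(=O)c1ccc(C)cc1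
F2 | step 12 | rac-3-[4-(allyloxy)-3-prenylphenyl]-5,7-bis(TBS-oxy)-6-prenyl-3-(p-tolylsulfonyl)chroman-4-one | O=C1c2c(O[Si](C)(C)C(C)(C)C)c(CC=C(C)C)c(O[Si](C)(C)C(C)(C)C)cc2OCC1(c1ccc(OCC=C)c(CC=C(C)C)c1)S(=O)(=O)c1ccc(C)cc1
F3 | step 12 | (R)-3-[4-(allyloxy)-3-prenylphenyl]-5,7-bis(TBS-oxy)-6-prenylchroman-4-one | CC(C)=CCc1cc([C@@H]2COc3cc(O[Si](C)(C)C(C)(C)C)c(CC=C(C)C)c(O[Si](C)(C)C(C)(C)C)c3C2=O)ccc1OCC=C
F4 | step 10 | rac-2-[4-(allyloxy)-3-prenylphenyl]-2-(p-tolylsulfonyl)ethyl methanesulfonate | CC(C)=CCc1cc(C(COS(C)(=O)=O)S(=O)(=O)c2ccc(C)cc2)ccc1OCC=C
F5 | step 10 | 1-(allyloxy)-2-prenyl-4-[1-(p-tolylsulfonyl)ethenyl]benzene | CC(C)=CCc1cc(C(=C)S(=O)(=O)c2ccc(C)cc2)ccc1OCC=C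
F6 | step 3 | 3,5-dihydroxy-4-prenylphenyl pivalate | CC(C)=CCc1c(O)cc(OC(=O)C(C)(C)C)cc1O
F7 | step 3 | 3,5-bis(TBS-oxy)-4-prenylphenyl pivalate | CC(C)=CCc1c(O[Si](C)(C)C(C)(C)C)cc(OC(=O)C(C)(C)C)cc1O[Si](C)(C)C(C)(C)C
F8 | step 4 | rac-1-(allyloxy)-4-{2-[3,5-bis(TBS-oxy)-4-prenylphenoxy]-1-(p-tolylsulfonyl)ethyl}-2-prenylbenzene | CC(C)=CCc1cc(C(COc2cc(O[Si](C)(C)C(C)(C)C)c(CC=C(C)C)c(O[Si](C)(C)C(C)(C)C)c2)S(=O)(=O)c2ccc(C)cc2)ccc1OCC=C
A1 | alternative 1 | 6,3′-diprenylgenistein, 5,7-dihydroxy-3-(4-hydroxy-3-prenylphenyl)-6-prenylchromen-4-one | CC(C)=CCc1cc(-c2coc3cc(O)c(CC=C(C)C)c(O)c3c2=O)ccc1O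
A2 | alternative 1 | methyl 4-[5-(4-hydroxy-3-prenylphenyl)-4-oxo-4H-pyran-2-yl]-3-oxo-2-prenylbutanoate | COC(=O)C(CC=C(C)C)C(=O)Cc1cc(=O)c(-c2ccc(O)c(CC=C(C)C)c2)co1
A3 | alternative 2 | rac-5,7-bis(methoxymethoxy)-3-[4-(methoxymethoxy)-3-prenylphenyl]-6-prenylchroman-4-one | CC(C)=CCc1cc(C2COc3cc(OCOC)c(CC=C(C)C)c(OCOC)c3C2=O)ccc1OCOC
A4 | alternative 2 | 3,5-bis(methoxymethoxy)-4-prenyl-2-(trimethylsilyl)phenyl trifluoromethanesulfonate | C[Si](C)(C)c1c(OS(=O)(=O)C(F)(F)F)cc(OCOC)c(CC=C(C)C)c1OCOC
A5 | alternative 2 | 2-[4-(methoxymethoxy)-3-prenylphenyl]acrylic acid | C=C(C(=O)O)c1ccc(OCOC)c(CC=C(C)C)c1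
A6 | alternative 3 | (R)-5,7-bis(TBS-oxy)-3-[4-(TBS-oxy)-3-prenylphenyl]-6-prenylchroman-4-one | CC(C)=CCc1cc([C@@H]2COc3cc(O[Si](C)(C)C(C)(C)C)c(CC=C(C)C)c(O[Si](C)(C)C(C)(C)C)c3C2=O)ccc1O[Si](C)(C)C(C)(C)C
A7 | alternative 3 | 2-diazo-1-[2,4-bis(TBS-oxy)-6-methoxy-3-prenylphenyl]-2-[4-(TBS-oxy)-3-prenylphenyl]ethanone | COc1cc(O[Si](C)(C)C(C)(C)C)c(CC=C(C)C)c(O[Si](C)(C)C(C)(C)C)c1C(=O)C(=[N+]=[N-])c1ccc(O[Si](C)(C)C(C)(C)C)c(CC=C(C)C)c1
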